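**Retrosynthetic overview**
1. Target numbering: chroman O1, C2, C3, C4, C4a, C5 to C8, C8a. The hydroxy acid is traced back to a lactone in which the C5 oxygen and the carboxyl of the C6 side chain are tied into a temporary six-membered pyranone ring. That lactone comes from the corresponding coumarin by ligand-controlled conjugate reduction (benzylic centre), and the prenyl group from an aryl bromide.
2. Key disconnection: the dihydropyran ring is cut at C4–C3 and O1–C2 into (E)-but-2-ene and an o-quinone methide released from an ortho-hydroxybenzyl alcohol. A catalytic asymmetric inverse-electron-demand hetero-Diels–Alder reaction sets both methyl-bearing centres at once.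
3. Enabling feature: the C4 methylene sits on C4a next to the O1-bearing C8a, so O1=C8a–C4a=C4 is a latent 1-oxadiene, and the trans C2/C3 methyl pair is (E)-but-2-ene. Because the second phenolic oxygen (at C5) is locked in the pyranone ring, only O1 can become the quinone methide oxygen; a bromine at C8 blocks the last ring position.
4. The cycloaddition precursor is made from commercial 5,7-dihydroxy-4-propylcoumarin by formylation at the future C4a, O-methylation, bromination and reduction. The coumarin ring also steers the formylation and later serves as the prochiral enoate.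
5. Ring order: benzene and pyranone rings are bought; the dihydropyran ring is closed in step 5; the pyranone ring is reduced in step 7 and opened in step 8.

Key step: step 5

Remark: the enantiomer of the chiral acid (step 5) that gives the drawn configuration is chosen by a pilot run. The sense of induction of the bisphosphine (step 7) is assumed as written; the mirror-image ligand is used if a pilot run shows the opposite sense.

**Step 1**
Reactants: 1 5,7-dihydroxy-4-propyl-2H-chromen-2-one
Product: 3 5,7-dihydroxy-2-oxo-4-propyl-2H-chromene-8-carbaldehyde, via iminium dichlorophosphate 2 (not isolated)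
Conditions: POCl3 (1.2 equiv), DMF (3 equiv), MeCN, 0 °C to rt; then H2O, 60 °C
Reagents that add atoms: N,N-dimethylformamide, CN(C)C=O; water, O
Why: Vilsmeier–Haack formylation should occur at C-8, the most nucleophilic carbon of 5,7-dihydroxy-4-alkylcoumarins (ortho to the 7-OH, para to the 5-OH, the site at which this ring system is also acylated), and the iminium salt 2 is hydrolysed on work-up.

**Step 2**
Reactants: 3 5,7-dihydroxy-2-oxo-4-propyl-2H-chromene-8-carbaldehyde
Product: 4 7-hydroxy-5-methoxy-2-oxo-4-propyl-2H-chromene-8-carbaldehyde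
Conditions: MeI (1.05 equiv), K2CO3 (1.1 equiv), acetone, rt
Reagents that add atoms: iodomethane, CI
Why: Williamson ether synthesis under limiting base should methylate the free 5-OH (para to the formyl group) selectively, because the 7-OH is held in a hydrogen bond to the 8-formyl group.

**Step 3**
Reactants: 4 7-hydroxy-5-methoxy-2-oxo-4-propyl-2H-chromene-8-carbaldehyde
Product: 5 6-bromo-7-hydroxy-5-methoxy-2-oxo-4-propyl-2H-chromene-8-carbaldehyde
Conditions: NBS (1.0 equiv), MeCN, 0 °C, dark
Reagents that add atoms: N-bromosuccinimide, O=C1CCC(=O)N1Br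
Why: electrophilic aromatic bromination should take the only unsubstituted ring carbon C-6 (ortho to the 7-OH and the 5-OMe); the bromine blocks the ring against quinone methide self-alkylation and is the later handle for the prenyl group.

**Step 4**
Reactants: 5 6-bromo-7-hydroxy-5-methoxy-2-oxo-4-propyl-2H-chromene-8-carbaldehyde
Product: 6 6-bromo-7-hydroxy-8-(hydroxymethyl)-5-methoxy-4-propyl-2H-chromen-2-one
Conditions: NaBH4 (1.0 equiv), THF/MeOH, –10 °C; pH 7 phosphate buffer
Reagents that add atoms: none
Why: chemoselective NaBH4 reduction of the aldehyde at low temperature should leave the conjugated lactone untouched and give the ortho-hydroxybenzyl alcohol that serves as quinone methide precursor.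

**Step 5**
Reactants: 6 6-bromo-7-hydroxy-8-(hydroxymethyl)-5-methoxy-4-propyl-2H-chromen-2-one; 7 (E)-but-2-ene
Product: 9 (8S,9R)-6-bromo-5-methoxy-8,9-dimethyl-4-propyl-9,10-dihydro-2H,8H-pyrano[2,3-f]chromen-2-one, via o-quinone methide 8 (not isolated)
Conditions: IDPi (confined BINOL-derived imidodiphosphorimidate Brønsted acid, 3,3'-diaryl, N-triflyl core; 5 mol%, of the handedness required for 9), 7 (20 equiv, condensed in), 5 Å MS, CHCl3, –30 °C to 0 °C, sealed tube
Reagents that add atoms: (E)-but-2-ene, C/C=C/C
Why: Proposed new method: the confined chiral acid ionises the benzylic alcohol of 6 to the hydrogen-bonded o-quinone methide 8 (in protonated form a 2,4,6-trioxygenated benzyl cation), whose oxadiene O=C7–C8=CH2 adds (E)-but-2-ene in an asynchronous concerted inverse-electron-demand hetero-Diels–Alder reaction in which C–C bond formation leads and C–O bond formation follows inside the ion pair. The closest known reaction type is the chiral Brønsted acid catalysed enantioselective [4+2] cycloaddition of in situ generated o-quinone methides with styrenes and with tethered unactivated alkenes, and the step goes beyond it in using an unsubstituted methylene quinone methide and a simple 1,2-dialkyl alkene in intermolecular fashion. The dihydropyran ring is closed by this intermolecular [4+2] annulation, the four oxadiene atoms joining the two alkene carbons. The trans relation of the two new stereocentres C-8 and C-9 follows from suprafacial addition to the E alkene, and their absolute configuration (8S,9R) from the catalyst, whose confined anion stays bound at the quinone methide oxygen and should admit the small alkene with only one of its enantiotopic faces. The step needs chemoselectivity for cycloaddition over quinone methide oligomerisation and site selectivity for the O-7 oxadiene, which are secured by full substitution of the benzene ring (bromine at C-6), by the lactone that ties up the other phenolic oxygen, and by the large excess of alkene.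

**Step 6**
Reactants: 9 (8S,9R)-6-bromo-5-methoxy-8,9-dimethyl-4-propyl-9,10-dihydro-2H,8H-pyrano[2,3-f]chromen-2-one; 10 tributyl(3-methylbut-2-en-1-yl)stannane
Product: 11 (8S,9R)-5-methoxy-8,9-dimethyl-6-(3-methylbut-2-en-1-yl)-4-propyl-9,10-dihydro-2H,8H-pyrano[2,3-f]chromen-2-one
Conditions: Pd2(dba)3 (2.5 mol%), P(t-Bu)3 (6 mol%), CsF (2.2 equiv), dioxane, 90 °C
Reagents that add atoms: tributyl(3-methylbut-2-en-1-yl)stannane, CCCC[Sn](CCCC)(CCCC)CC=C(C)C
Why: Stille coupling, in which the bulky electron-rich phosphine should promote oxidative addition of the hindered aryl bromide, fluoride activates the stannane, and the prenyl group is transferred through its primary carbon (linear product); the neutral conditions leave the lactone and both stereocentres untouched.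

**Step 7**
Reactants: 11 (8S,9R)-5-methoxy-8,9-dimethyl-6-(3-methylbut-2-en-1-yl)-4-propyl-9,10-dihydro-2H,8H-pyrano[2,3-f]chromen-2-one
Product: 13 (4R,8S,9R)-5-methoxy-8,9-dimethyl-6-(3-methylbut-2-en-1-yl)-4-propyl-3,4,9,10-tetrahydro-2H,8H-pyrano[2,3-f]chromen-2-one, via silyl ketene acetal 12 (not isolated)
Conditions: Cu(OAc)2·H2O (5 mol%), (S)-DTBM-SEGPHOS (5.5 mol%), (EtO)2MeSiH (1.5 equiv), toluene, 0 °C to rt; then pH 7 buffer/THF
Reagents that add atoms: none
Why: copper hydride (CuH) catalysed asymmetric conjugate reduction of a β,β-disubstituted unsaturated lactone, in which the bisphosphine should control the face of hydride delivery to C-4 and so set the (4R) centre under catalyst control, while the remote chroman centres do not interfere, the isolated prenyl double bond is inert and the silyl ketene acetal 12 shields the lactone from over-reduction until work-up.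

**Step 8**
Reactants: 13 (4R,8S,9R)-5-methoxy-8,9-dimethyl-6-(3-methylbut-2-en-1-yl)-4-propyl-3,4,9,10-tetrahydro-2H,8H-pyrano[2,3-f]chromen-2-one
Product: 15 (3R)-3-[(2S,3R)-5-hydroxy-7-methoxy-2,3-dimethyl-8-(3-methylbut-2-en-1-yl)-3,4-dihydro-2H-chromen-6-yl]hexanoic acid, via dilithium salt 14 (not isolated)
Conditions: LiOH·H2O (3 equiv), THF/H2O, 0 °C to rt; then 1 M HCl to pH 4, 0 °C
Reagents that add atoms: lithium hydroxide, [Li+].[OH-]
Why: saponification of the aryl lactone should release the phenol and the carboxylic acid without touching a stereocentre (the benzylic C–H is β to the carboxylate), and cold acidification to pH 4 avoids relactonisation and spares the prenyl group, which has no free phenol next to it.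

**Compound list**
1 | 5,7-dihydroxy-4-propyl-2H-chromen-2-one (commercial) | CCCC1=CC(=O)Oc2cc(O)cc(O)c12 | starting material
2 | [(5,7-dihydroxy-2-oxo-4-propyl-2H-chromen-8-yl)methylidene]dimethylammonium dichlorophosphate | CCCC1=CC(=O)Oc2c(C=[N+](C)C)c(O)cc(O)c12.[O-]P(=O)(Cl)Cl | intermediate
3 | 5,7-dihydroxy-2-oxo-4-propyl-2H-chromene-8-carbaldehyde | CCCC1=CC(=O)Oc2c(C=O)c(O)cc(O)c12 | intermediate
4 | 7-hydroxy-5-methoxy-2-oxo-4-propyl-2H-chromene-8-carbaldehyde | CCCC1=CC(=O)Oc2c(C=O)c(O)cc(OC)c12 | intermediate
5 | 6-bromo-7-hydroxy-5-methoxy-2-oxo-4-propyl-2H-chromene-8-carbaldehyde | CCCC1=CC(=O)Oc2c(C=O)c(O)c(Br)c(OC)c12 | intermediate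
6 | 6-bromo-7-hydroxy-8-(hydroxymethyl)-5-methoxy-4-propyl-2H-chromen-2-one | CCCC1=CC(=O)Oc2c(CO)c(O)c(Br)c(OC)c12 | intermediate
7 | (E)-but-2-ene (commercial) | C/C=C/C | starting material
8 | 6-bromo-5-methoxy-8-methylidene-4-propyl-2H-chromene-2,7(8H)-dione (o-quinone methide) | CCCC1=CC(=O)OC2=C1C(OC)=C(Br)C(=O)C2=C | intermediate
9 | (8S,9R)-6-bromo-5-methoxy-8,9-dimethyl-4-propyl-9,10-dihydro-2H,8H-pyrano[2,3-f]chromen-2-one | CCCC1=CC(=O)Oc2c1c(OC)c(Br)c3c2C[C@@H](C)[C@H](C)O3 | intermediate
10 | tributyl(3-methylbut-2-en-1-yl)stannane (commercial) | CCCC[Sn](CCCC)(CCCC)CC=C(C)C | starting material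
11 | (8S,9R)-5-methoxy-8,9-dimethyl-6-(3-methylbut-2-en-1-yl)-4-propyl-9,10-dihydro-2H,8H-pyrano[2,3-f]chromen-2-one | CCCC1=CC(=O)Oc2c1c(OC)c(CC=C(C)C)c3c2C[C@@H](C)[C@H](C)O3 | intermediate
12 | (4R,8S,9R)-2-{[diethoxy(methyl)silyl]oxy}-5-methoxy-8,9-dimethyl-6-(3-methylbut-2-en-1-yl)-4-propyl-9,10-dihydro-4H,8H-pyrano[2,3-f]chromene | CCC[C@@H]1C=C(O[Si](C)(OCC)OCC)Oc2c1c(OC)c(CC=C(C)C)c3c2C[C@@H](C)[C@H](C)O3 | intermediate
13 | (4R,8S,9R)-5-methoxy-8,9-dimethyl-6-(3-methylbut-2-en-1-yl)-4-propyl-3,4,9,10-tetrahydro-2H,8H-pyrano[2,3-f]chromen-2-one | CCC[C@@H]1CC(=O)Oc2c1c(OC)c(CC=C(C)C)c3c2C[C@@H](C)[C@H](C)O3 | intermediate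
14 | dilithium (3R)-3-[(2S,3R)-7-methoxy-2,3-dimethyl-8-(3-methylbut-2-en-1-yl)-5-oxido-3,4-dihydro-2H-chromen-6-yl]hexanoate | CCC[C@H](CC(=O)[O-])c1c([O-])c2c(c(CC=C(C)C)c1OC)O[C@@H](C)[C@H](C)C2.[Li+].[Li+] | intermediate
15 | (3R)-3-[(2S,3R)-5-hydroxy-7-methoxy-2,3-dimethyl-8-(3-methylbut-2-en-1-yl)-3,4-dihydro-2H-chromen-6-yl]hexanoic acid | CCC[C@H](CC(=O)O)c1c(O)c2c(c(CC=C(C)C)c1OC)O[C@@H](C)[C@H](C)C2 | target

**Summary**
Total step count: 8. Longest linear sequence: 8 steps (from 1 to 15).

**Steps most likely to fail**

Step 5 (Proposed new method). The confined acid may discriminate the enantiotopic faces of the small alkene poorly, and a stepwise cationic pathway may leak into hydride shift or quinone methide oligomerisation. The fallback uses known chemistry, sets out from 6 and comes back at 9.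
- 6 is combined with propanal, catalytic acetic acid and the enantiomer of α,α-diphenylprolinol trimethylsilyl ether that gives the (9R) centre. Enamine Michael addition to the quinone methide followed by hemiacetalisation again forms both ring bonds and should give the lactol (9R)-6-bromo-8-hydroxy-5-methoxy-9-methyl-4-propyl-9,10-dihydro-2H,8H-pyrano[2,3-f]chromen-2-one F1.
- Wittig methylenation (Ph3P=CH2, THF, 0 °C) should open it to 6-bromo-7-hydroxy-5-methoxy-8-[(2R)-2-methylbut-3-en-1-yl]-4-propyl-2H-chromen-2-one F2.
- Markovnikov oxymercuration with Hg(OCOCF3)2 (THF, 0 °C) should reclose the ring through a chair-like transition state with both substituents equatorial (trans), giving the organomercurial (8R,9R)-6-bromo-5-methoxy-9-methyl-4-propyl-8-[(trifluoroacetoxymercurio)methyl]-9,10-dihydro-2H,8H-pyrano[2,3-f]chromen-2-one F3. This is reduced in the same flask with NaBH4/NaOH to 9.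

Step 7. Hydride delivery to the β-carbon next to the peri methoxy group may be slow or poorly face-selective, and the lactone may be over-reduced. The fallback sets out from 11 and comes back at 15, bypassing 13.
- 11 is opened with NaOH (2.2 equiv, MeOH/H2O) to disodium (2Z)-3-[(2S,3R)-7-methoxy-2,3-dimethyl-8-(3-methylbut-2-en-1-yl)-5-oxido-3,4-dihydro-2H-chromen-6-yl]hex-2-enoate F4.
- F4 is hydrogenated as the carboxylate with Ru(OAc)2(BINAP) (whichever enantiomer gives 3R; H2 4 atm, MeOH). This carboxylate-directed asymmetric hydrogenation should leave the isolated prenyl double bond untouched.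
- Acidification to pH 4 at 0 °C should then give 15.

Step 6. The prenyl group may be transferred with allylic transposition to the 1,1-dimethylallyl isomer, or coupling at the doubly ortho-substituted bromide may stall. The fallback sets out from 9 and comes back at 11.
- 9 is coupled with allyltributylstannane under the same Pd2(dba)3/P(t-Bu)3/CsF conditions, where no regiochemical ambiguity exists, to give (8S,9R)-5-methoxy-8,9-dimethyl-6-(prop-2-en-1-yl)-4-propyl-9,10-dihydro-2H,8H-pyrano[2,3-f]chromen-2-one F5.
- The prenyl terminus is then built by olefin cross-metathesis with 2-methylbut-2-ene (second-generation Grubbs catalyst, CH2Cl2, 40 °C) to give 11.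

**Further compounds**
F1 | step 5 | (9R)-6-bromo-8-hydroxy-5-methoxy-9-methyl-4-propyl-9,10-dihydro-2H,8H-pyrano[2,3-f]chromen-2-one (anomer mixture) | CCCC1=CC(=O)Oc2c1c(OC)c(Br)c3c2C[C@@H](C)C(O)O3
F2 | step 5 | 6-bromo-7-hydroxy-5-methoxy-8-[(2R)-2-methylbut-3-en-1-yl]-4-propyl-2H-chromen-2-one | CCCC1=CC(=O)Oc2c1c(OC)c(Br)c(O)c2C[C@@H](C)C=C
F3 | step 5 | (8R,9R)-6-bromo-5-methoxy-9-methyl-4-propyl-8-[(trifluoroacetoxymercurio)methyl]-9,10-dihydro-2H,8H-pyrano[2,3-f]chromen-2-one | CCCC1=CC(=O)Oc2c1c(OC)c(Br)c3c2C[C@@H](C)[C@H](C[Hg]OC(=O)C(F)(F)F)O3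
F4 | step 7 | disodium (2Z)-3-[(2S,3R)-7-methoxy-2,3-dimethyl-8-(3-methylbut-2-en-1-yl)-5-oxido-3,4-dihydro-2H-chromen-6-yl]hex-2-enoate | CCC/C(=C/C(=O)[O-])c1c([O-])c2c(c(CC=C(C)C)c1OC)O[C@@H](C)[C@H](C)C2.[Na+].[Na+]
F5 | step 6 | (8S,9R)-5-methoxy-8,9-dimethyl-6-(prop-2-en-1-yl)-4-propyl-9,10-dihydro-2H,8H-pyrano[2,3-f]chromen-2-one | CCCC1=CC(=O)Oc2c1c(OC)c(CC=C)c3c2C[C@@H](C)[C@H](C)O3
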